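All constants are assumed; the flask was simulated.

You want L from J, and J has two routes to it, one with the proton Z and one without, while it also waits reversibly as X.

    J ⇌ X (K1 = 0.35, k1 = 0.053 s⁻¹)
    D ⇌ Q, rate k2*(cs2 - [Q]) while solid is left; crystals form when [Q] > cs2 (cs2 = 48 mM, k2 = 0.40 s⁻¹)
    J + Z → Q + Z + L (k3 = 4.4 M⁻¹ s⁻¹)
    Q ⇌ G + Z, settled at all times (K4 = 1.6 × 10⁻¹⁰ M)
    J → Q + L (k5 = 0.019 s⁻¹)

J 0.10 M (fed, over 20 s); Z 0.0100 M; time 40 s

* part of the J that has reacted at 40 s
* pH of the solution at 40 s

- Z is the free proton; pH is minus the decimal logarithm of its molar concentration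
- Q is meant together with its D
- solid, in amounts per volume of the solution: D
- what has gone from J into another species counts as reacted, even if it can come back
- run time (flask): 40 s

Z comes out of its route unchanged. Even with the whole charge standing as Q, the balance gives c_G = 1.60 × 10⁻⁹ M, far less than c_Z. So c_Z holds at its charge and the pH is 2.00. No rate that uses J contains Q, G or D, so the crystals stay out of the sum.

With c_Z constant, both routes are pseudo-first-order in J:

k_L = 0.019 s⁻¹ + 4.4 M⁻¹ s⁻¹ × 0.0100 M = 0.0630 s⁻¹

X and J relax towards balance with a half-life of 3.39 s, shorter than the feed. So treat J + X as one pool with 1/(1 + 0.35) of it free: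

κ = k_L / (1 + 0.35) = 0.0467 s⁻¹

You carry κ, the first-order loss constant of the pool J + X, from here on.

Pool at the end of the feed, as a part of the charge: (1 − e^(−κ·20 s)) / (κ·20 s) = 65.0%

Pool at 40 s, after decay: 25.6%

Free J at balance: 18.9%, so 81.1% has reacted, X counted as reacted.

That is my number, but its weak link is the balance. Once the feed stops, J falls and X trails it. Let X fall with κ as well, and its own equation gives a new ratio:

c_X/c_J = 0.053 s⁻¹ / (0.151 s⁻¹ − κ) = 0.506

Splitting the pool by this ratio raises the reacted part to 83.0%.

The forecast gave 82.7% and pH 2, treating J as “a linear feed-and-decay system”.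

The flask gives 82.7% and pH 2.00, with 17% of the J free at 40.0 s.

In this flask at 19.8 s, the route through Z uses J 2.3 times as fast as the route without it, with half-lives of 16 s and 36 s. The route with the shorter half-life is the one whose term in κ holds c_Z. In the neighbour flask with 0.0060 M of Z, κ is 0.0336 s⁻¹, lower than in this flask. The pool is then 37.2% and the ratio 0.450, so 74.3% has reacted. The simulation of that flask gives 74.5%.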